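**Strategy.** Everything hinges on cutting the C4–C4a bond of ring C. Acid 17, a (2R,3R)-3-aryl-3-aryloxy-2-silyloxypropanoic acid, already holds the O1–C2 ether, both stereocentres, the C8 prenyl group and the 3'-geranyl chain. Turned into a mixed anhydride, it acylates ring A and thereby closes the six-membered ring C in a single operation. The step exploits the electronic and steric situation of C4a in ring A. Three oxygens push electron density onto it (O1 and O5 from ortho, O7 from para). Its only rival next to O1, C8, is occupied by prenyl, so nothing but the 8-prenyl chromanone can form. A catalytic nucleophilic epoxidation and an invertive phenoxide opening supply the stereocentres.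

Key step: step 12

Assumption: the sense of induction in step 5 is assigned by analogy with simple cinnamoyl substrates, for which the (S)-configured binaphthol-type ligand leads to the (2R,3S)-epoxide; both ligand antipodes are commercial.

Step 1
Reactants: 1 4-iodophenol; 2 geranyl bromide
Product: 3 ortho-geranylated iodophenol (2-[(2E)-3,7-dimethylocta-2,6-dien-1-yl]-4-iodophenol)
Conditions: NaH (1 equiv per 1), 1 (1.5 equiv), toluene, 0 °C → rt
Reagents that add atoms: none
Why: ortho-C-allylation of a sodium phenoxide held as a tight ion pair in a non-polar solvent proceeds by SN2 at the primary allylic carbon, so the E alkene and the linear chain are kept, and the excess of 1 limits double alkylation.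

Step 2
Reactants: 3 ortho-geranylated iodophenol
Product: 4 TIPS ether of 3 ([2-geranyl-4-iodophenoxy]triisopropylsilane)
Conditions: TIPSCl, imidazole, DMF, rt
Reagents that add atoms: triisopropylsilyl chloride, CC(C)[Si](Cl)(C(C)C)C(C)C
Why: standard imidazole-promoted O-silylation, with TIPS chosen because phenolic TIPS ethers resist amines, phenoxide and dilute acid far better than phenolic TBS ethers yet still fall to fluoride.

Step 3
Reactants: 4 TIPS ether of 3; 5 acrylic acid
Product: 6 cinnamic acid ((E)-3-[3-geranyl-4-(triisopropylsilyloxy)phenyl]prop-2-enoic acid)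
Conditions: Pd(OAc)2 (5 mol %), P(o-tol)3 (10 mol %), Et3N, MeCN, 80 °C; citric acid wash
Reagents that add atoms: none
Why: the Mizoroki–Heck coupling of an aryl iodide with an acrylic acceptor gives the E alkene by syn insertion and syn β-hydride elimination, and the trisubstituted geranyl alkenes are too hindered, and too remote from the C–Pd bond (meta), to compete.

Step 4
Reactants: 6 cinnamic acid
Product: 8 cinnamoylpyrrole ((E)-3-[3-geranyl-4-(triisopropylsilyloxy)phenyl]-1-(pyrrol-1-yl)prop-2-en-1-one), via acylimidazole 7 (not isolated)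
Conditions: CDI (1.1 equiv), THF, rt; then pyrrole (2 equiv), DBU (0.2 equiv), 40 °C
Reagents that add atoms: 1,1'-carbonyldiimidazole, O=C(n1ccnc1)n1ccnc1 (its imidazolyl group is carried only by 7); pyrrole, c1cc[nH]c1
Why: DBU-catalysed acyl transfer from an acylimidazole to a weakly acidic azole (N-acylation) is downhill because imidazole is the better leaving group, and it avoids HCl and strong base next to the alkenes and the aryl silyl ether.

Step 5
Reactants: 8 cinnamoylpyrrole
Product: 9 trans-epoxy acylpyrrole ([(2R,3S)-3-[3-geranyl-4-(triisopropylsilyloxy)phenyl]oxiran-2-yl](pyrrol-1-yl)methanone)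
Conditions: Sm(O-i-Pr)3/(S)-H8-BINOL/Ph3As=O (1:1:1, 5 mol %), TBHP (decane, 1.5 equiv), 4 Å MS, THF–toluene, rt
Reagents that add atoms: tert-butyl hydroperoxide, CC(C)(C)OO
Why: in this Weitz–Scheffer-type catalytic asymmetric epoxidation of an α,β-unsaturated N-acylpyrrole the chiral samarium binaphthoxide binds the acyl oxygen and delivers tert-butylperoxide to one face of the β-carbon, the enolate closes faster than it rotates so that the trans (2R,3S)-epoxide should result, and the nucleophilic oxidant ignores the electron-rich geranyl alkenes.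

Step 6
Reactants: 9 trans-epoxy acylpyrrole
Product: 10 allyl glycidate (allyl (2R,3S)-3-[3-geranyl-4-(triisopropylsilyloxy)phenyl]oxirane-2-carboxylate)
Conditions: allyl alcohol (10 equiv), DBU (0.2 equiv), CH2Cl2, 0 °C → rt
Reagents that add atoms: allyl alcohol, C=CCO
Why: N-acylpyrroles behave as active esters, so base-catalysed alcoholysis (acyl substitution) is much faster than any attack on the epoxide and leaves both stereocentres untouched, and the allyl ester is chosen because it can later be removed without hydroxide.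

Step 7
Reactants: 11 phloroglucinol; 12 prenyl bromide
Product: 13 C-prenylphloroglucinol (2-(3-methylbut-2-en-1-yl)benzene-1,3,5-triol)
Conditions: 11 (3 equiv), KOH (1 equiv per 11), H2O, 0 °C → rt
Reagents that add atoms: none
Why: C-alkylation of the ambident phloroglucinolate in water, where hydrogen bonding masks the oxygens, is the usual entry to mono-C-prenylated phloroglucinols, and the excess of water-soluble 11 limits polyalkylation.

Step 8
Reactants: 13 C-prenylphloroglucinol
Product: 14 bis-silylated phenol (2-(3-methylbut-2-en-1-yl)-3,5-bis(triisopropylsilyloxy)phenol)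
Conditions: TIPSCl (2.05 equiv), imidazole, DMF, 0 °C → rt
Reagents that add atoms: triisopropylsilyl chloride, CC(C)[Si](Cl)(C(C)C)C(C)C
Why: in this sterically graded O-silylation the unhindered hydroxyl para to prenyl reacts first, the two hydroxyls flanking prenyl are equivalent so the second silylation gives one compound, and the third is slowed by buttressing, which leaves free the hydroxyl ortho to prenyl that becomes O1.

Step 9
Reactants: 10 allyl glycidate; 14 bis-silylated phenol
Product: 15 hydroxy ester (allyl (2R,3R)-3-[3-geranyl-4-(triisopropylsilyloxy)phenyl]-2-hydroxy-3-[2-prenyl-3,5-bis(triisopropylsilyloxy)phenoxy]propanoate)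
Conditions: 14 (1.2 equiv), Cs2CO3 (0.25 equiv), 4 Å MS, DMF, 40 °C
Reagents that add atoms: none
Why: in this base-catalysed phenolysis of a 3-arylglycidate (SN2 epoxide opening) the caesium phenoxide attacks the benzylic carbon anti to the epoxide oxygen, inverting it (3S to 3R) and leaving C2 (R) untouched, the non-acidic medium precludes benzylic ionisation, the polar aprotic solvent favours O- over C-alkylation, and 14 reprotonates the alkoxide so that catalytic base suffices.

Step 10
Reactants: 15 hydroxy ester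
Product: 16 silyloxy ester (allyl (2R,3R)-2-(tert-butyldimethylsilyloxy)-3-[3-geranyl-4-(triisopropylsilyloxy)phenyl]-3-[2-prenyl-3,5-bis(triisopropylsilyloxy)phenoxy]propanoate)
Conditions: TBSOTf, 2,6-lutidine, CH2Cl2, −40 → 0 °C
Reagents that add atoms: tert-butyldimethylsilyl triflate, CC(C)(C)[Si](C)(C)OS(=O)(=O)C(F)(F)F
Why: silyl triflate with lutidine silylates hindered secondary α-hydroxy esters and is too weakly basic to epimerise the α-carbon or to expel the β-aryloxide.

Step 11
Reactants: 16 silyloxy ester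
Product: 17 aryloxy acid ((2R,3R)-2-(tert-butyldimethylsilyloxy)-3-[3-geranyl-4-(triisopropylsilyloxy)phenyl]-3-[2-prenyl-3,5-bis(triisopropylsilyloxy)phenoxy]propanoic acid)
Conditions: Pd(PPh3)4 (5 mol %), morpholine (2 equiv), THF, rt; pH 5 phosphate wash
Reagents that add atoms: none
Why: in the Tsuji–Trost deallylation Pd(0) ionises only the allyl ester and morpholine traps the π-allyl unit, so the acid is released under neutral conditions that spare the four silyl ethers, the alkenes and the α-stereocentre.

Step 12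
Reactants: 17 aryloxy acid
Product: 19 fully silylated sanggenol C ((2R,3R)-3-(tert-butyldimethylsilyloxy)-2-[3-geranyl-4-(triisopropylsilyloxy)phenyl]-8-prenyl-5,7-bis(triisopropylsilyloxy)chroman-4-one), via acyl trifluoroacetate 18 (not isolated)
Conditions: (CF3CO)2O (2 equiv), CH2Cl2 (0.01 M), −30 → 0 °C; poured into cold aq NaHCO3
Reagents that add atoms: trifluoroacetic anhydride, O=C(OC(=O)C(F)(F)F)C(F)(F)F (its acyl group is carried only by 18)
Why: TFAA converts 17 into the acyl trifluoroacetate 18, whose acyl carbon is attacked by C4a of ring A, and loss of trifluoroacetate and of the Wheland proton gives the aryl ketone and restores aromaticity. The closest known chemistry is the intramolecular Friedel–Crafts acylation of 3-aryloxypropanoic acids to chroman-4-ones through mixed anhydrides or acid chlorides. Ring C closes in a 6-exo-trig mode at the anhydride carbonyl (6-enolendo with respect to the arene). No stereocentre is created; C2 and C3 are only carried through, and their trans relationship lets the aryl and OTBS groups sit equatorial in the closing ring. Site selectivity is built into the substrate: C4a is activated by O1, O5 and O7, C8 is blocked by prenyl, C6 is out of reach of the three-atom tether, and high dilution suppresses intermolecular acylation at C6. The weak activation avoids a free α-silyloxy acylium ion, which could lose CO, and the only acid present is dilute CF3CO2H below 0 °C, which should be too weak to protonate the trisubstituted alkenes, ionise the C2–O1 bond or enolise C3.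

Step 13
Reactants: 19 fully silylated sanggenol C
Product: 20 sanggenol C ((2R,3R)-3,5,7-trihydroxy-2-[3-geranyl-4-hydroxyphenyl]-8-prenylchroman-4-one)
Conditions: TBAF/AcOH (1:1, 6 equiv), THF, 0 °C → rt, Ar; pH 6 buffer
Reagents that add atoms: none
Why: fluoride cleaves all four Si–O bonds while acetic acid keeps the liberated phenols protonated, which prevents base-induced opening of ring C, epimerisation at C2 or C3 and aerial oxidation, and no acid strong enough to cyclise the ortho-prenyl or ortho-geranyl phenols is present.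

**Compound list**

1 | 4-iodophenol | Oc1ccc(I)cc1 | starting material
2 | geranyl bromide | CC(C)=CCC/C(C)=C/CBr | starting material
3 | 2-geranyl-4-iodophenol | CC(C)=CCC/C(C)=C/Cc1cc(I)ccc1O | intermediate
4 | (2-geranyl-4-iodophenoxy)triisopropylsilane | CC(C)=CCC/C(C)=C/Cc1cc(I)ccc1O[Si](C(C)C)(C(C)C)C(C)C | intermediate
5 | acrylic acid | C=CC(=O)O | starting material
6 | (E)-3-[3-geranyl-4-(TIPSO)phenyl]prop-2-enoic acid | CC(C)=CCC/C(C)=C/Cc1cc(/C=C/C(=O)O)ccc1O[Si](C(C)C)(C(C)C)C(C)C | intermediate
7 | acylimidazole of 6 | CC(C)=CCC/C(C)=C/Cc1cc(/C=C/C(=O)n2ccnc2)ccc1O[Si](C(C)C)(C(C)C)C(C)C | intermediate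
8 | (E)-N-cinnamoylpyrrole derived from 6 | CC(C)=CCC/C(C)=C/Cc1cc(/C=C/C(=O)n2cccc2)ccc1O[Si](C(C)C)(C(C)C)C(C)C | intermediate
9 | (2R,3S)-trans-epoxy N-acylpyrrole | CC(C)=CCC/C(C)=C/Cc1cc([C@@H]2O[C@H]2C(=O)n3cccc3)ccc1O[Si](C(C)C)(C(C)C)C(C)C | intermediate
10 | allyl (2R,3S)-trans-glycidate | CC(C)=CCC/C(C)=C/Cc1cc([C@@H]2O[C@H]2C(=O)OCC=C)ccc1O[Si](C(C)C)(C(C)C)C(C)C | intermediate
11 | phloroglucinol | Oc1cc(O)cc(O)c1 | starting material
12 | prenyl bromide | CC(C)=CCBr | starting material
13 | 2-prenylphloroglucinol | CC(C)=CCc1c(O)cc(O)cc1O | intermediate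
14 | 2-prenyl-3,5-bis(TIPSO)phenol | CC(C)=CCc1c(O)cc(O[Si](C(C)C)(C(C)C)C(C)C)cc1O[Si](C(C)C)(C(C)C)C(C)C | intermediate
15 | allyl (2R,3R)-3-aryl-3-aryloxy-2-hydroxypropanoate | CC(C)=CCC/C(C)=C/Cc1cc([C@@H](Oc2cc(O[Si](C(C)C)(C(C)C)C(C)C)cc(O[Si](C(C)C)(C(C)C)C(C)C)c2CC=C(C)C)[C@@H](O)C(=O)OCC=C)ccc1O[Si](C(C)C)(C(C)C)C(C)C | intermediate
16 | allyl (2R,3R)-3-aryl-3-aryloxy-2-(TBSO)propanoate | CC(C)=CCC/C(C)=C/Cc1cc([C@@H](Oc2cc(O[Si](C(C)C)(C(C)C)C(C)C)cc(O[Si](C(C)C)(C(C)C)C(C)C)c2CC=C(C)C)[C@@H](O[Si](C)(C)C(C)(C)C)C(=O)OCC=C)ccc1O[Si](C(C)C)(C(C)C)C(C)C | intermediate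
17 | (2R,3R)-3-aryl-3-aryloxy-2-(TBSO)propanoic acid | CC(C)=CCC/C(C)=C/Cc1cc([C@@H](Oc2cc(O[Si](C(C)C)(C(C)C)C(C)C)cc(O[Si](C(C)C)(C(C)C)C(C)C)c2CC=C(C)C)[C@@H](O[Si](C)(C)C(C)(C)C)C(=O)O)ccc1O[Si](C(C)C)(C(C)C)C(C)C | intermediate
18 | mixed anhydride of 17 with trifluoroacetic acid | CC(C)=CCC/C(C)=C/Cc1cc([C@@H](Oc2cc(O[Si](C(C)C)(C(C)C)C(C)C)cc(O[Si](C(C)C)(C(C)C)C(C)C)c2CC=C(C)C)[C@@H](O[Si](C)(C)C(C)(C)C)C(=O)OC(=O)C(F)(F)F)ccc1O[Si](C(C)C)(C(C)C)C(C)C | intermediate
19 | (2R,3R)-3-O-TBS-5,7,4'-tri-O-TIPS-sanggenol C | CC(C)=CCC/C(C)=C/Cc1cc([C@H]2Oc3c(CC=C(C)C)c(O[Si](C(C)C)(C(C)C)C(C)C)cc(O[Si](C(C)C)(C(C)C)C(C)C)c3C(=O)[C@@H]2O[Si](C)(C)C(C)(C)C)ccc1O[Si](C(C)C)(C(C)C)C(C)C | intermediate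
20 | sanggenol C, (2R,3R) | CC(C)=CCC/C(C)=C/Cc1cc([C@H]2Oc3c(CC=C(C)C)c(O)cc(O)c3C(=O)[C@@H]2O)ccc1O | target

**Step count**

- Total step count: 13.
- Longest linear sequence: 11 steps (steps 1–6 and 9–13). The ring A branch (steps 7 and 8) joins at step 9.

**Steps most likely to fail**

**1. Step 12.** The activated acyl group may lose CO. The acid set free may protonate the alkenes or heterolyse the benzylic C2–O1 bond. Crowding between the O1 substituent and the 5-silyloxy group may slow the closure enough for intermolecular acylation to compete.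

The fallback sets out from 17 and comes back at 19. It keeps the C4–C4a bond formation but changes the class of electrophile.
- Acid 17 is condensed with dimethylamine (EDC, HOBt, i-Pr2NEt, CH2Cl2) to the N,N-dimethylamide F1.
- Tf2O with 2,6-di-tert-butyl-4-methylpyridine in CH2Cl2 (−78 → 0 °C) turns F1 into an O-triflyl iminium ion.
- C4a attacks this ion in a Vilsmeier–Haack-type cyclisation to give the cyclic iminium triflate F2.
- Aqueous NaHCO3/THF hydrolyses F2 to 19.

This electrophile cannot decarbonylate. Every proton is scavenged, and the base is too hindered to deprotonate the α-carbon.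

**2. Step 9.** Attack of the hindered phenoxide may be slow. Ester-centred side processes could then compete: acyl transfer, or α-deprotonation followed by expulsion of the aryloxide. Silyl migration between oxygens and attack through carbon are further risks.

The fallback sets out from 10 (with 14) and comes back at 17. It removes the ester before the C–O bond is made.
- DIBAL-H (CH2Cl2, −78 °C) reduces 10 to the (2S,3S)-epoxy alcohol F3.
- Phenoxide opening of such 3-arylglycidols at the benzylic carbon with inversion is the established entry to 3-aryl-3-aryloxypropane-1,2-diols. With 14 and catalytic Cs2CO3 in DMF it should give the (2S,3R)-diol F4.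
- TEMPO/PhI(OAc)2 in MeCN–H2O oxidises only the primary alcohol, giving the (2R,3R)-hydroxy acid F5.
- TBSOTf with 2,6-lutidine gives the silyl ether silyl ester F6.
- A wash with AcOH–THF–H2O cleaves the silyl ester of F6 and delivers 17.

**3. Step 5.** Conjugate addition of the peroxide to the donor-substituted cinnamoyl system may be sluggish. The rare-earth catalyst may be deactivated by traces of water or azole. Facial selectivity may be insufficient.

The fallback sets out from 8 and comes back at 10. It replaces Lewis-acid catalysis by iminium catalysis.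
- DIBAL-H (1.1 equiv, CH2Cl2, −78 °C), followed by collapse of the pyrrolyl carbinol on work-up, gives the (E)-enal F7.
- A diarylprolinol silyl ether catalyst with aqueous H2O2 in CH2Cl2 performs a nucleophilic epoxidation that is again blind to the isolated alkenes. The catalyst antipode is chosen for the (2R,3S) series, and the product is the trans-epoxy aldehyde F8.
- Pinnick oxidation (NaClO2, NaH2PO4, large excess of 2-methyl-2-butene) gives the acid. It is kept as the sodium glycidate F9 to avoid decarboxylation.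
- Allyl bromide in DMF converts F9 into 10.

**Further compounds**

F1 | step 12 | (2R,3R)-N,N-dimethylamide of 17 | CC(C)=CCC/C(C)=C/Cc1cc([C@@H](Oc2cc(O[Si](C(C)C)(C(C)C)C(C)C)cc(O[Si](C(C)C)(C(C)C)C(C)C)c2CC=C(C)C)[C@@H](O[Si](C)(C)C(C)(C)C)C(=O)N(C)C)ccc1O[Si](C(C)C)(C(C)C)C(C)C
F2 | step 12 | C4 dimethyliminium triflate of 19 (spatially as 19; the C3 descriptor becomes S by CIP ranking only) | CC(C)=CCC/C(C)=C/Cc1cc([C@H]2Oc3c(CC=C(C)C)c(O[Si](C(C)C)(C(C)C)C(C)C)cc(O[Si](C(C)C)(C(C)C)C(C)C)c3C(=[N+](C)C)[C@@H]2O[Si](C)(C)C(C)(C)C)ccc1O[Si](C(C)C)(C(C)C)C(C)C.[O-]S(=O)(=O)C(F)(F)F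
F3 | step 9 | [(2S,3S)-3-[3-geranyl-4-(TIPSO)phenyl]oxiran-2-yl]methanol | CC(C)=CCC/C(C)=C/Cc1cc([C@@H]2O[C@H]2CO)ccc1O[Si](C(C)C)(C(C)C)C(C)C
F4 | step 9 | (2S,3R)-3-aryl-3-aryloxypropane-1,2-diol | CC(C)=CCC/C(C)=C/Cc1cc([C@@H](Oc2cc(O[Si](C(C)C)(C(C)C)C(C)C)cc(O[Si](C(C)C)(C(C)C)C(C)C)c2CC=C(C)C)[C@@H](O)CO)ccc1O[Si](C(C)C)(C(C)C)C(C)C
F5 | step 9 | (2R,3R)-3-aryl-3-aryloxy-2-hydroxypropanoic acid | CC(C)=CCC/C(C)=C/Cc1cc([C@@H](Oc2cc(O[Si](C(C)C)(C(C)C)C(C)C)cc(O[Si](C(C)C)(C(C)C)C(C)C)c2CC=C(C)C)[C@@H](O)C(=O)O)ccc1O[Si](C(C)C)(C(C)C)C(C)C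
F6 | step 9 | tert-butyldimethylsilyl ester of 17 | CC(C)=CCC/C(C)=C/Cc1cc([C@@H](Oc2cc(O[Si](C(C)C)(C(C)C)C(C)C)cc(O[Si](C(C)C)(C(C)C)C(C)C)c2CC=C(C)C)[C@@H](O[Si](C)(C)C(C)(C)C)C(=O)O[Si](C)(C)C(C)(C)C)ccc1O[Si](C(C)C)(C(C)C)C(C)C
F7 | step 5 | (E)-3-[3-geranyl-4-(TIPSO)phenyl]prop-2-enal | CC(C)=CCC/C(C)=C/Cc1cc(/C=C/C=O)ccc1O[Si](C(C)C)(C(C)C)C(C)C
F8 | step 5 | (2R,3S)-3-[3-geranyl-4-(TIPSO)phenyl]oxirane-2-carbaldehyde | CC(C)=CCC/C(C)=C/Cc1cc([C@@H]2O[C@H]2C=O)ccc1O[Si](C(C)C)(C(C)C)C(C)C
F9 | step 5 | sodium (2R,3S)-3-[3-geranyl-4-(TIPSO)phenyl]oxirane-2-carboxylate | CC(C)=CCC/C(C)=C/Cc1cc([C@@H]2O[C@H]2C(=O)[O-])ccc1O[Si](C(C)C)(C(C)C)C(C)C.[Na+]
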